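The route cuts the seven-membered ring at C7–C8 and C9–C10. C8(CH3)=C9 is taken as a propyne unit, and C7–C6(O)–C5–C1–C10 as a 1-silyloxyvinyl cyclopropane whose three-membered ring (C1, C5, C10) is fused to the cyclopentanone. One rhodium-catalysed [5+2] cycloaddition closes the seven-membered ring, forms both ring bonds and leaves C4 (ketone) and C6 (silyl enol ether) differentiated, with quaternary C1 untouched. Propyne is used as its 1-trimethylsilyl derivative so that the silyl group fixes the orientation of the alkyne; it is removed later by protodesilylation. The cyclopropane comes from an asymmetric intramolecular cyclopropanation, and C4, C5 and C6 are set afterwards.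

Key step: step 5

Remark: atoms carry daucane numbers (C1 quaternary methyl carbon, C2 and C3 CH2, C4 carbinol carbon with isopropyl, C5 ring-fusion CH, C6 ester carbon, C7 CH2, C8 methyl-bearing alkene carbon, C9 alkene CH, C10 CH2); β is the face of the C1 methyl group.
Remark: the bis(oxazoline) antipode that gives the (1S,5R) ketone in step 3 is used; its sense of induction is assumed to be assignable in a trial run.

Step 1
Reactants: 1 acetylacetone (pentane-2,4-dione); 2 3-chloro-2-methylprop-1-ene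
Product: 4 7-methyloct-7-ene-2,4-dione, via acetylacetone dilithium dianion 3 (not isolated)
Conditions: LiN(i-Pr)2 (2.1 equiv), THF, 0 °C; then 2, 0 °C to rt; aq NH4Cl
Reagents that add atoms: none
Why: Double deprotonation gives the 1,3-dianion, whose terminal carbanion is the more reactive site and is alkylated by the allylic chloride (γ-alkylation of a β-diketone dianion); no stereocenter is formed.

Step 2
Reactants: 4 7-methyloct-7-ene-2,4-dione
Product: 5 3-diazo-7-methyloct-7-ene-2,4-dione
Conditions: 4-acetamidobenzenesulfonyl azide, Et3N, MeCN, 0 °C to rt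
Reagents that add atoms: 4-acetamidobenzenesulfonyl azide, CC(=O)Nc1ccc(cc1)S(=O)(=O)N=[N+]=[N-]
Why: Regitz diazo transfer to the doubly activated C3 methylene of the β-diketone; no stereocenter is formed.

Step 3
Reactants: 5 3-diazo-7-methyloct-7-ene-2,4-dione
Product: 6 (1S,5R)-1-acetyl-5-methylbicyclo[3.1.0]hexan-2-one
Conditions: [Cu(MeCN)4]PF6 (5 mol %), (S,S)-t-Bu-box (6 mol %), toluene, 50 °C, slow addition of 5
Reagents that add atoms: none
Why: Loss of N2 gives a copper carbene that adds across the tethered 1,1-disubstituted alkene (asymmetric intramolecular cyclopropanation of an α-diazo-β-dicarbonyl compound); the C2-symmetric bis(oxazoline) ligand selects the alkene face and so sets both cyclopropane carbons (daucane C1 and C5) at once, their cis relationship being enforced by the bicyclo[3.1.0] ring.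

Step 4
Reactants: 6 (1S,5R)-1-acetyl-5-methylbicyclo[3.1.0]hexan-2-one
Product: 8 (1S,5R)-1-[1-(tert-butyldimethylsilyloxy)ethenyl]-5-methylbicyclo[3.1.0]hexan-2-one, via acetyl lithium enolate 7 (not isolated)
Conditions: LiN(i-Pr)2 (1.05 equiv), THF, −78 °C; TBSCl, DMPU, −78 to 0 °C
Reagents that add atoms: tert-butyldimethylsilyl chloride, CC(C)(C)[Si](C)(C)Cl
Why: Under kinetic control the hindered amide base is expected to remove a proton from the exposed acetyl methyl group rather than from ring C3, and O-silylation traps that enolate (kinetic silyl enol ether formation); the two cyclopropane stereocenters are not touched.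

Step 5
Reactants: 8 (1S,5R)-1-[1-(tert-butyldimethylsilyloxy)ethenyl]-5-methylbicyclo[3.1.0]hexan-2-one; 9 trimethyl(prop-1-yn-1-yl)silane (1-(trimethylsilyl)propyne, the silyl-capped form of propyne)
Product: 10 (3aR)-8-[(tert-butyldimethylsilyl)oxy]-3a,6-dimethyl-5-(trimethylsilyl)-3,3a,4,7-tetrahydroazulen-1(2H)-one (C4 ketone, C5=C6 silyl enol ether, C8=C9 alkene with SiMe3 on C9)
Conditions: [Rh(CO)2Cl]2 (5 mol %), 9 (3 equiv), ClCH2CH2Cl, 80 °C, sealed tube
Reagents that add atoms: none
Why: [Rh(CO)2Cl]2 delivers monovalent rhodium that binds the silyloxyvinyl group of 8 and inserts into the cyclopropane bond C5–C10, giving a rhodacycle with a σ-bond to C10 and a π-allyl over C5–C6–C7; the alkyne then inserts into the Rh–C7 bond (C7–C8) and reductive elimination joins C9 to C10. The closest known reaction type is the rhodium-catalysed intermolecular [5+2] cycloaddition of vinylcyclopropanes with alkynes. The seven-membered ring is closed in the final C(sp2)–C(sp3) reductive elimination from the eight-membered rhodacycle, so that the ring is annulated onto the intact cyclopentanone. No stereocenter is formed: C1 keeps the configuration from step 3 and C5 becomes sp2. The step needs cleavage of C5–C10 and not of C5–C1, which the substrate secures because C10 gives a primary alkyl–rhodium bond in a fused rhodacycle while C1 is quaternary (and, bearing no hydrogen, cannot divert the Rh–C10 intermediate by β-hydride elimination). It also needs the methyl-bearing alkyne carbon at C7, which the trimethylsilyl group of 9 secures: in the insertion the larger alkyne substituent stays on the rhodium-bound carbon, away from the forming C7–C8 bond, and therefore ends on C9.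

Step 6
Reactants: 10 (3aR)-8-[(tert-butyldimethylsilyl)oxy]-3a,6-dimethyl-5-(trimethylsilyl)-3,3a,4,7-tetrahydroazulen-1(2H)-one
Product: 11 (1R,3aR)-8-[(tert-butyldimethylsilyl)oxy]-3a,6-dimethyl-1-(propan-2-yl)-5-(trimethylsilyl)-1,2,3,3a,4,7-hexahydroazulen-1-ol (C4 hydroxyl β, isopropyl α)
Conditions: i-PrMgCl, CeCl3 (anhydrous), THF, −78 to −40 °C; pH 7 phosphate buffer
Reagents that add atoms: isopropylmagnesium chloride, CC(C)[Mg]Cl
Why: The weakly basic isopropylcerium reagent adds 1,2 to the C4 carbonyl with little enolisation or β-hydride reduction (Imamoto organocerium addition), and is expected to approach from the α face, opposite the C1 methyl group that projects over the β face of the five-membered ring, so that the new C4 hydroxyl is β.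

Step 7
Reactants: 11 (1R,3aR)-8-[(tert-butyldimethylsilyl)oxy]-3a,6-dimethyl-1-(propan-2-yl)-5-(trimethylsilyl)-1,2,3,3a,4,7-hexahydroazulen-1-ol
Product: 12 (3R,3aR,8aR)-3-hydroxy-6,8a-dimethyl-3-(propan-2-yl)-7-(trimethylsilyl)-2,3,3a,5,8,8a-hexahydroazulen-4(1H)-one (trans-fused ketol, H5 α)
Conditions: TBAF (1.1 equiv), AcOH (1.5 equiv), THF, −78 to 0 °C
Reagents that add atoms: none
Why: Buffered fluoride cleaves the enol silyl ether (the vinyl–SiMe3 group is inert) and the C5=C6 enolate is protonated at C5 (desilylation with kinetic protonation); protonation from the α face, anti to the C1 methyl group, should give the trans-fused ketol in which C6 lies away from the α-isopropyl group and the cis C4 hydroxyl hydrogen-bonds to the C6 carbonyl, while the acetic acid buffer suppresses retro-aldol cleavage and migration of the C8=C9 bond.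

Step 8
Reactants: 12 (3R,3aR,8aR)-3-hydroxy-6,8a-dimethyl-3-(propan-2-yl)-7-(trimethylsilyl)-2,3,3a,5,8,8a-hexahydroazulen-4(1H)-one
Product: 13 (3R,3aS,4S,8aR)-6,8a-dimethyl-3-(propan-2-yl)-7-(trimethylsilyl)-1,2,3,3a,4,5,8,8a-octahydroazulene-3,4-diol (C6 hydroxyl α)
Conditions: Me4NBH(OAc)3, MeCN/AcOH (1:1), −30 to −20 °C
Reagents that add atoms: none
Why: Evans–Saksena reduction: the C4 hydroxyl exchanges onto boron and delivers hydride intramolecularly to the β face of the C6 carbonyl, so that the new C6 hydroxyl is α, anti to the C4 hydroxyl and cis to H5.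

Step 9
Reactants: 13 (3R,3aS,4S,8aR)-6,8a-dimethyl-3-(propan-2-yl)-7-(trimethylsilyl)-1,2,3,3a,4,5,8,8a-octahydroazulene-3,4-diol
Product: 14 (3R,3aS,4S,8aR)-6,8a-dimethyl-3-(propan-2-yl)-1,2,3,3a,4,5,8,8a-octahydroazulene-3,4-diol (jaeschkeanadiol, the parent diol of the target)
Conditions: p-TsOH·H2O (0.5 equiv), MeCN/H2O (20:1), 0 °C to rt
Reagents that add atoms: none
Why: Acid-mediated ipso-protodesilylation of the vinylsilane: protonation at the silicon-bearing C9 gives a tertiary C8 cation stabilised by the β C–Si bond, and loss of the silyl group returns the C8=C9 double bond in place; no stereocenter is involved and the dilute acid should leave the tertiary alcohol alone.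

Step 10
Reactants: 15 4-hydroxycinnamic acid ((2E)-3-(4-hydroxyphenyl)prop-2-enoic acid)
Product: 17 (2E)-3-{4-[(tert-butyldimethylsilyl)oxy]phenyl}prop-2-enoic acid, via bis-silylated coumarate 16 (not isolated)
Conditions: TBSCl (2.3 equiv), imidazole, DMF, rt; then AcOH, THF/H2O, rt
Reagents that add atoms: tert-butyldimethylsilyl chloride, CC(C)(C)[Si](C)(C)Cl
Why: Both acidic OH groups are silylated and the far more labile silyl ester is then hydrolysed selectively (phenol protection as an aryl silyl ether); the E double bond is unchanged.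

Step 11
Reactants: 14 (3R,3aS,4S,8aR)-6,8a-dimethyl-3-(propan-2-yl)-1,2,3,3a,4,5,8,8a-octahydroazulene-3,4-diol; 17 (2E)-3-{4-[(tert-butyldimethylsilyl)oxy]phenyl}prop-2-enoic acid
Product: 19 (3R,3aS,4S,8aR)-3-hydroxy-6,8a-dimethyl-3-(propan-2-yl)-1,2,3,3a,4,5,8,8a-octahydroazulen-4-yl (2E)-3-{4-[(tert-butyldimethylsilyl)oxy]phenyl}prop-2-enoate, via mixed anhydride 18 (not isolated)
Conditions: 17, 2,4,6-trichlorobenzoyl chloride, Et3N, THF, rt; then 14, DMAP, toluene, rt to 40 °C
Reagents that add atoms: none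
Why: Yamaguchi esterification: the mixed anhydride 18 acylates DMAP and then the secondary C6 hydroxyl, the tertiary C4 hydroxyl being too hindered to react; acylation at oxygen keeps the C6 configuration.

Step 12
Reactants: 19 (3R,3aS,4S,8aR)-3-hydroxy-6,8a-dimethyl-3-(propan-2-yl)-1,2,3,3a,4,5,8,8a-octahydroazulen-4-yl (2E)-3-{4-[(tert-butyldimethylsilyl)oxy]phenyl}prop-2-enoate
Product: 20 (3R,3aS,4S,8aR)-3-hydroxy-6,8a-dimethyl-3-(propan-2-yl)-1,2,3,3a,4,5,8,8a-octahydroazulen-4-yl (2E)-3-(4-hydroxyphenyl)prop-2-enoate (CNP0265426.1)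
Conditions: TBAF, AcOH, THF, 0 °C
Reagents that add atoms: none
Why: Fluoride cleaves the aryl silyl ether (desilylation) and the acetic acid buffer keeps the phenoxide from attacking the cinnamate ester; no stereocenter is touched.

Compound list
1 | acetylacetone (pentane-2,4-dione) | CC(=O)CC(C)=O | starting material
2 | 3-chloro-2-methylprop-1-ene | CC(=C)CCl | starting material
3 | acetylacetone dilithium dianion | [Li+].[Li+].C=C([O-])C=C(C)[O-] | intermediate (not isolated)
4 | 7-methyloct-7-ene-2,4-dione | CC(=O)CC(=O)CCC(C)=C | intermediate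
5 | 3-diazo-7-methyloct-7-ene-2,4-dione | CC(=O)C(=[N+]=[N-])C(=O)CCC(C)=C | intermediate
6 | (1S,5R)-1-acetyl-5-methylbicyclo[3.1.0]hexan-2-one | CC(=O)[C@]12C[C@@]1(C)CCC2=O | intermediate
7 | lithium enolate of the acetyl group of 6 | [Li+].C=C([O-])[C@]12C[C@@]1(C)CCC2=O | intermediate (not isolated)
8 | (1S,5R)-1-[1-(tert-butyldimethylsilyloxy)ethenyl]-5-methylbicyclo[3.1.0]hexan-2-one | C=C(O[Si](C)(C)C(C)(C)C)[C@]12C[C@@]1(C)CCC2=O | intermediate
9 | trimethyl(prop-1-yn-1-yl)silane | CC#C[Si](C)(C)C | starting material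
10 | (3aR)-8-[(tert-butyldimethylsilyl)oxy]-3a,6-dimethyl-5-(trimethylsilyl)-3,3a,4,7-tetrahydroazulen-1(2H)-one | CC1=C([Si](C)(C)C)C[C@@]2(C)CCC(=O)C2=C(O[Si](C)(C)C(C)(C)C)C1 | intermediate
11 | (1R,3aR)-8-[(tert-butyldimethylsilyl)oxy]-3a,6-dimethyl-1-(propan-2-yl)-5-(trimethylsilyl)-1,2,3,3a,4,7-hexahydroazulen-1-ol | CC1=C([Si](C)(C)C)C[C@@]2(C)CC[C@@](O)(C(C)C)C2=C(O[Si](C)(C)C(C)(C)C)C1 | intermediate
12 | (3R,3aR,8aR)-3-hydroxy-6,8a-dimethyl-3-(propan-2-yl)-7-(trimethylsilyl)-2,3,3a,5,8,8a-hexahydroazulen-4(1H)-one | CC1=C([Si](C)(C)C)C[C@@]2(C)CC[C@@](O)(C(C)C)[C@@H]2C(=O)C1 | intermediate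
13 | (3R,3aS,4S,8aR)-6,8a-dimethyl-3-(propan-2-yl)-7-(trimethylsilyl)-1,2,3,3a,4,5,8,8a-octahydroazulene-3,4-diol | CC1=C([Si](C)(C)C)C[C@@]2(C)CC[C@@](O)(C(C)C)[C@@H]2[C@@H](O)C1 | intermediate
14 | (3R,3aS,4S,8aR)-6,8a-dimethyl-3-(propan-2-yl)-1,2,3,3a,4,5,8,8a-octahydroazulene-3,4-diol | CC1=CC[C@@]2(C)CC[C@@](O)(C(C)C)[C@@H]2[C@@H](O)C1 | intermediate
15 | 4-hydroxycinnamic acid | OC(=O)/C=C/c1ccc(O)cc1 | starting material
16 | tert-butyldimethylsilyl (2E)-3-{4-[(tert-butyldimethylsilyl)oxy]phenyl}prop-2-enoate | CC(C)(C)[Si](C)(C)OC(=O)/C=C/c1ccc(O[Si](C)(C)C(C)(C)C)cc1 | intermediate (not isolated)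
17 | (2E)-3-{4-[(tert-butyldimethylsilyl)oxy]phenyl}prop-2-enoic acid | OC(=O)/C=C/c1ccc(O[Si](C)(C)C(C)(C)C)cc1 | intermediate
18 | (2E)-3-{4-[(tert-butyldimethylsilyl)oxy]phenyl}prop-2-enoic 2,4,6-trichlorobenzoic anhydride | O=C(/C=C/c1ccc(O[Si](C)(C)C(C)(C)C)cc1)OC(=O)c1c(Cl)cc(Cl)cc1Cl | intermediate (not isolated)
19 | (3R,3aS,4S,8aR)-3-hydroxy-6,8a-dimethyl-3-(propan-2-yl)-1,2,3,3a,4,5,8,8a-octahydroazulen-4-yl (2E)-3-{4-[(tert-butyldimethylsilyl)oxy]phenyl}prop-2-enoate | CC1=CC[C@@]2(C)CC[C@@](O)(C(C)C)[C@@H]2[C@@H](OC(=O)/C=C/c2ccc(O[Si](C)(C)C(C)(C)C)cc2)C1 | intermediate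
20 | (3R,3aS,4S,8aR)-3-hydroxy-6,8a-dimethyl-3-(propan-2-yl)-1,2,3,3a,4,5,8,8a-octahydroazulen-4-yl (2E)-3-(4-hydroxyphenyl)prop-2-enoate | CC1=CC[C@@]2(C)CC[C@@](O)(C(C)C)[C@@H]2[C@@H](OC(=O)/C=C/c2ccc(O)cc2)C1 | target

Total step count: 12. Longest linear sequence: 11 steps (steps 1 to 9, 11 and 12); step 10 is the side branch.

Steps most likely to fail

Step 5. The eight-membered rhodacycle may fail to undergo reductive elimination between the silyl-bearing alkenyl carbon and the neopentyl C10, so that the catalyst stalls or the vinylcyclopropane is consumed by rearrangement. The fallback sets out from 8 and gives up substrate control of orientation in exchange for turnover. Propyne gas is used without a silyl group under the cationic catalyst [Rh(C10H8)(cod)]SbF6. The cycloadduct (3aR)-8-[(tert-butyldimethylsilyl)oxy]-3a,6-dimethyl-3,3a,4,7-tetrahydroazulen-1(2H)-one F1 then has to be separated from any regioisomeric adduct. F1 is taken through the operations of step 6 to (1R,3aR)-8-[(tert-butyldimethylsilyl)oxy]-3a,6-dimethyl-1-(propan-2-yl)-1,2,3,3a,4,7-hexahydroazulen-1-ol F2 and of step 7 to (3R,3aR,8aR)-3-hydroxy-6,8a-dimethyl-3-(propan-2-yl)-2,3,3a,5,8,8a-hexahydroazulen-4(1H)-one F3. Directed reduction of F3 as in step 8 comes back to the route at 14, so step 9 is no longer needed.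

Step 7. The enolate may be protonated on the β face, next to the small C4 hydroxyl, which would give the cis ring fusion; the ketol may also suffer retro-aldol opening or double-bond migration under fluoride. The fallback sets out from 11 and replaces the protonation by a stereospecific 1,2-hydride shift.
- Oxalic acid in wet THF ionises the tertiary allylic alcohol and hydrolyses the enol ether (Stork–Danheiser-type transposition). This gives (8aR)-6,8a-dimethyl-3-(propan-2-yl)-7-(trimethylsilyl)-1,2,8,8a-tetrahydroazulen-4(5H)-one F4; material of either configuration at C4 converges here.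
- (S)-Me-CBS with BH3·SMe2 should give, under reagent control, the 6β-alcohol (4R,8aR)-6,8a-dimethyl-3-(propan-2-yl)-7-(trimethylsilyl)-1,2,4,5,8,8a-hexahydroazulen-4-ol F5.
- VO(acac)2 with t-BuOOH epoxidises C4=C5 on the face of the hydroxyl to (3R,3aS,4R,8aR)-3,3a-epoxy-6,8a-dimethyl-3-(propan-2-yl)-7-(trimethylsilyl)-1,2,3,3a,4,5,8,8a-octahydroazulen-4-ol F6.
- ZnBr2 or BF3·OEt2 in CH2Cl2 at low temperature then induces the semipinacol shift of the C6 hydrogen to C5, anti to the departing epoxide oxygen. H5 becomes α, the oxygen stays on C4 as the β hydroxyl and C6 becomes the ketone, which is 12.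

Step 6. Enolisation at C3 or β-hydride transfer from the secondary organometallic may compete with addition to the hindered, vinylogous-ester-type carbonyl, and the face selectivity rests on one remote methyl group. Material of the wrong C4 configuration can be recycled through F4 above. The fallback sets out from 10 and brings in the three carbons as an sp2 nucleophile without β-hydrogens.
- CH2=C(CH3)MgBr with CeCl3 gives (1R,3aR)-8-[(tert-butyldimethylsilyl)oxy]-3a,6-dimethyl-1-(prop-1-en-2-yl)-5-(trimethylsilyl)-1,2,3,3a,4,7-hexahydroazulen-1-ol F7.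
- TBAF with AcOH gives (3S,3aR,8aR)-3-hydroxy-6,8a-dimethyl-3-(prop-1-en-2-yl)-7-(trimethylsilyl)-2,3,3a,5,8,8a-hexahydroazulen-4(1H)-one F8.
- Me4NBH(OAc)3 gives (3S,3aS,4S,8aR)-6,8a-dimethyl-3-(prop-1-en-2-yl)-7-(trimethylsilyl)-1,2,3,3a,4,5,8,8a-octahydroazulene-3,4-diol F9.
- Hydrogenation of the 1,1-disubstituted alkene alone with H2 and RhCl(PPh3)3 comes back to the route at 13.

Further compounds
F1 | step 5 | (3aR)-8-[(tert-butyldimethylsilyl)oxy]-3a,6-dimethyl-3,3a,4,7-tetrahydroazulen-1(2H)-one | CC1=CC[C@@]2(C)CCC(=O)C2=C(O[Si](C)(C)C(C)(C)C)C1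
F2 | step 5 | (1R,3aR)-8-[(tert-butyldimethylsilyl)oxy]-3a,6-dimethyl-1-(propan-2-yl)-1,2,3,3a,4,7-hexahydroazulen-1-ol | CC1=CC[C@@]2(C)CC[C@@](O)(C(C)C)C2=C(O[Si](C)(C)C(C)(C)C)C1
F3 | step 5 | (3R,3aR,8aR)-3-hydroxy-6,8a-dimethyl-3-(propan-2-yl)-2,3,3a,5,8,8a-hexahydroazulen-4(1H)-one | CC1=CC[C@@]2(C)CC[C@@](O)(C(C)C)[C@@H]2C(=O)C1
F4 | step 7 | (8aR)-6,8a-dimethyl-3-(propan-2-yl)-7-(trimethylsilyl)-1,2,8,8a-tetrahydroazulen-4(5H)-one | CC1=C([Si](C)(C)C)C[C@@]2(C)CCC(C(C)C)=C2C(=O)C1
F5 | step 7 | (4R,8aR)-6,8a-dimethyl-3-(propan-2-yl)-7-(trimethylsilyl)-1,2,4,5,8,8a-hexahydroazulen-4-ol | CC1=C([Si](C)(C)C)C[C@@]2(C)CCC(C(C)C)=C2[C@H](O)C1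
F6 | step 7 | (3R,3aS,4R,8aR)-3,3a-epoxy-6,8a-dimethyl-3-(propan-2-yl)-7-(trimethylsilyl)-1,2,3,3a,4,5,8,8a-octahydroazulen-4-ol | CC1=C([Si](C)(C)C)C[C@@]2(C)CC[C@]3(C(C)C)O[C@]23[C@H](O)C1
F7 | step 6 | (1R,3aR)-8-[(tert-butyldimethylsilyl)oxy]-3a,6-dimethyl-1-(prop-1-en-2-yl)-5-(trimethylsilyl)-1,2,3,3a,4,7-hexahydroazulen-1-ol | CC1=C([Si](C)(C)C)C[C@@]2(C)CC[C@@](O)(C(C)=C)C2=C(O[Si](C)(C)C(C)(C)C)C1
F8 | step 6 | (3S,3aR,8aR)-3-hydroxy-6,8a-dimethyl-3-(prop-1-en-2-yl)-7-(trimethylsilyl)-2,3,3a,5,8,8a-hexahydroazulen-4(1H)-one | CC1=C([Si](C)(C)C)C[C@@]2(C)CC[C@@](O)(C(C)=C)[C@@H]2C(=O)C1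
F9 | step 6 | (3S,3aS,4S,8aR)-6,8a-dimethyl-3-(prop-1-en-2-yl)-7-(trimethylsilyl)-1,2,3,3a,4,5,8,8a-octahydroazulene-3,4-diol | CC1=C([Si](C)(C)C)C[C@@]2(C)CC[C@@](O)(C(C)=C)[C@@H]2[C@@H](O)C1
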